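Each molecule of target costs one reagent, so I keep the account of that reagent for the flask below.

    substrate + free catalyst ⇌ catalyst intermediate A (K1 = 6000 M⁻¹, k1 = 2270 M⁻¹ s⁻¹)
    reagent + catalyst intermediate A ⇌ catalyst intermediate B (K2 = 3010 M⁻¹, k2 = 71900 M⁻¹ s⁻¹)
    catalyst intermediate B ⇌ catalyst intermediate C (K3 = 5.8, k3 = 22.2 s⁻¹)
    catalyst intermediate C → released group + catalyst intermediate D (k4 = 0.481 s⁻¹)
    catalyst intermediate D → free catalyst + target (k5 = 0.602 s⁻¹)
    reagent + released group ⇌ idle adduct, settled at all times (K6 = 4600 M⁻¹)
    scavenger + released group → scavenged by-product (k7 = 594 M⁻¹ s⁻¹)

substrate 0.20 mM; reagent 0.190 mM; scavenger 0.200 mM; free catalyst 12 µM; time 6.0 min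

* part of the substrate that has reacted at 6.0 min
* share of the unused reagent that is free and not bound as idle adduct, at 6.0 min

- released group is meant together with its idle adduct
- run time (flask): 6.0 min

- **The charge:** I hold 0.190 mM of reagent against 0.20 mM of substrate and 0.200 mM of scavenger, so reagent is the limiting reagent. Reagent charge over substrate charge comes to 95.0%, and I call this share the reagent ceiling: the most of the substrate that can become target.
- **The loan:** The idle adduct only borrows reagent, since step 6 gives it back as scavenger removes released group, and the scavenger charge exceeds the reagent charge, so I expect this entry to close near zero.
- **The time:** Each turnover costs one lifetime of catalyst intermediate C plus one of catalyst intermediate D, together 3.74 s, and the reagent needs 15.8 turnovers. At full speed that takes 59.2 s, which is less than the 6.0 min run, so I expect the flask to come close to its ceiling and put the part reacted at 95.0%, knowing that the slowing tail keeps the true figure somewhat below this.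
- **The closing entry:** Released group starts at zero and is fed by the cycle through the run, so I have no exact figure for this entry by hand. As a rough size I take the amount of free released group whose removal by scavenger takes one run length, with the scavenger level set equal to it as a convenience of this estimate and not as a picture of the flask. That gives about 4.68 µM of free released group at the asked time, and the free share of unused reagent then comes to 97.9%.
- **The forecast:** It gives 91.2% reacted and 97.4% free, and says: “Reagent is limiting, and the adduct temporarily holds some of it.” My figure for the part reacted is higher, because mine is a ceiling and the forecast's is a point on the way to it.
- **The simulation:** The flask gives 91.3% reacted and 97.5% free.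
- **What follows:** In this flask at 6.00 min, the half-life of reagent by the forward turning of reagent and catalyst intermediate A into catalyst intermediate B alone is 0.16 min, short against the 6.0 min run, with 4.3% of the reagent charge still unused, and at 60.0 min the part reacted stands at 95.3%, level with the ceiling of 95.0%. In the neighbour flask with 0.076 mM of reagent the ceiling comes to 38.0%, and at 6.00 min that flask holds 38.0% of its substrate charge as target, with 0% of its reagent left.

All constants stand for no real mixture; no experiment stands behind them.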